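(The readings come from a simulation for substances that don't exist, and the scatter is random.)

5 questions stand on one charge put in 4 ways, and I answer them with a ledger of the starting material, which I treat as the limiting reagent for the target since its charge of 0.10 M stands below the 0.200 M of partner.

| flask | starting material | second substrate | partner | protic impurity | free catalyst | remark | time |
|---|---|---|---|---|---|---|---|
| dusk | 0.10 M | 0.10 M | 0.20 M | 0.010 M | 1 mM | run made earlier |  |
| winter | 0.10 M | 0.10 M | 0.40 M | 0.010 M | 1 mM | run made earlier |  |
| north | 0.10 M (fed, over 2.5 h) | 0.100 M | 0.200 M | 0.0100 M | 1.0 mM | all else is in the flask from the start; the feed brings no volume worth counting | 3.0 h |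
| south-east | 0.10 M | 0.100 M | 0.200 M | 0.0100 M | 1.0 mM | everything together at the start | 3.0 h |
| south | 0.10 M | 0.100 M | 0.200 M (fed, over 2.5 h) | 0.0100 M | 1.0 mM | all else is in the flask from the start; the feed brings no volume worth counting | 3.0 h |
| south-west | 0.10 M | 0.100 M | 0.200 M (in portions, 5, over 2.5 h) | 0.0100 M | 1.0 mM | first portion at the start, last at 2.5 h | 3.0 h |

- dusk (time / h: target / %): 0.250: 6.0; 0.500: 11.7; 1.33: 27.4; 3.00: 48.0
- winter (time / min: target / %): 4.00: 2.0; 10.0: 3.5; 25.0: 9.5; 50.0: 18.8

(readings scatter by 0.5 percentage points)

- what was read earlier has a scatter of 0.5 percentage points, one standard deviation

* which flask leads in amount of target, in percent of the starting material charged ("all alike" within 1.5 percentage points) (north / south-east / south / south-west / all alike)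
* how much target is there at the end, in percent of the starting material charged: north
* how much target is there at the end, in percent of the starting material charged: south-east
* how much target is there at the end, in percent of the starting material charged: south
* how much target is there at the end, in percent of the starting material charged: south-west

Dusk read at 0.500 h and winter read at 50.0 min, with twice the partner, run the same clock, so I enter no partner term. My clock is the share of the standing starting material that becomes target each hour, a pseudo-first-order constant:

clock from dusk = 0.249 h⁻¹; from winter = 0.250 h⁻¹

In north the charge arrives over 2.5 h, so I divide the clock's rate by the feed's rate, time drops out, and the books run like this: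

dosing number, clock times dosing time = 0.622

standing when the feed ends, as a share of the charge = 74.5 %

standing at 3.0 h = 65.7 %

booked as target = 34.3 %

Those two entries close my books for north, since I have only target and standing starting material to enter. Dusk's last reading runs a slower clock of 0.218 h⁻¹, and that clock books north at 30.9 %, so I commit to that span. South-east repeats dusk, so I take its 48.0 %, which puts it above north. For the partner-fed flasks I make no reckoning, since both earlier runs were charged with 0.20 M of partner or more, all of it at the start.

The forecast names south-east as leader, with 48 %, and gives north 33 %, south 44.5 % and south-west 46.5 %: “North starves the reaction of starting material”.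

South-east leads with 48.3 %, and north gives 34.2 %, south 44.6 % and south-west 45.6 %.

    starting material + free catalyst ⇌ catalyst intermediate A (K = 8.82 M⁻¹, k = 7.12 M⁻¹ min⁻¹)
    partner + catalyst intermediate A → free catalyst + target (k = 61.5 M⁻¹ min⁻¹)
    second substrate + free catalyst ⇌ catalyst intermediate B (K = 5.50 M⁻¹, k = 315 M⁻¹ min⁻¹)
    partner + catalyst intermediate B → free catalyst + second product (k = 6.40 M⁻¹ min⁻¹)
    starting material + partner → uncatalysed product (k = 0.0111 M⁻¹ min⁻¹)
    partner + protic impurity → quenched reagent (k = 0.990 M⁻¹ min⁻¹)

South-east's lead over south-west, the nearest flask, is 2.7 percentage points against a margin of 1.5 points, so a run would have to bring that lead inside the margin for the forecast's leader to give way to all alike. My standing entry for north, 65.7 %, meets 54.8 % of starting material left at 3.00 h, beside 34.2 % target and 10.9 % uncatalysed product. For the same flask as south-east read at 8.0 h, the clock books 86.3 % as target, and that flask holds 72.1 % target, 20.2 % uncatalysed product and 7.77 % starting material.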